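## The problem

The target is a 20-membered ring in which two benzene rings are joined twice. In this text ring A is the resorcinol-type ring (A1 ether carbon, A3 hydroxyl carbon, A5 chain carbon, with A2, A4 and A6 unsubstituted). Ring B is the pyrogallol-type ring (B1 ether carbon, B2 and B6 hydroxyl carbons, B4 chain carbon). The chain is twelve methylene groups, C1 at B4 to C12 at A5.

- There is no stereocentre and no double bond, so the selectivity questions are regiochemistry on ring A and closure of a large ring against oligomerisation.
- The ether oxygen sits on B1 between two oxygenated carbons, so any plan that arylates the ring B phenol uses a nucleophile hindered on both sides.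
- The free triphenol, with its electron-rich ring B, is sensitive to air under basic conditions. The B2 and B6 oxygens are therefore carried as methyl ethers and released last, under acidic, non-oxidising conditions.
- The saturated chain has no functional handle, so a bond made inside it by olefination, metathesis or extrusion must be followed by a reduction.
- The enabling feature is ring A: hydroxyl (A3), aryloxy (A1) and alkyl (A5) alternate with three CH positions. This is the pattern formed when a vinylketene carrying the chain on its internal vinyl carbon combines with an alkynyl ether of the ring B phenol. A1 and A2 then come from the alkyne, A3 to A6 from the ketene, and the O–B1 bond is never made by arylation.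
- The two functions this requires, an acid-labile aryl ynol ether and an acid- and light-sensitive diazo ketone, dictate the order of the steps before ring closure.

## Retrosynthesis

**Unmasking (26 from 25 from 24).** The last bonds cut are the two O–CH3 bonds at B2 and B6 and, before them, the A2–Si bond of silylphenol 24. Methyl ethers are chosen because they survive organolithium reagents, enolate chemistry, light and heat and leave under acid. The silyl group is the cap of the alkyne used earlier; it sits on the most electron-rich carbon of ring A, so it can be removed by ipso-protonation. The forward steps need only acid (24 to 25) and BBr3 (25 to 26).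

**Ring A and the macrocycle together (24 from 18).** Four bonds of ring A are cut at once: A5–A6, A2–A3, A1–A6 and A3–A4. This opens ring A and the 20-membered ring in one operation and leads to the acyclic diazo enone 18, which holds only ring B. Cutting the ether or a chain bond instead would require both arenes to be bought and joined at the hindered oxygen before a separate ring closure. The forward reaction asks for a photochemical Wolff rearrangement to a vinylketene, a regioselective [2+2] cycloaddition with the tethered ynol ether across a sixteen-atom tether, and thermal electrocyclic reorganisation to the phenol, all at high dilution.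

**Diazo group (18 from 16).** The C=N2 unit is traced to the methyl group of enone 16 by detrifluoroacetylative diazo transfer. Acylation of diazomethane is not an option for an enone because of dipolar cycloaddition to the double bond. The forward step needs kinetic enolisation at the methyl group and an ynol ether that ignores the sulfonyl azide.

**Methylidene and the C12–A5 bond (16 from 15 from 12 and 13).** The methylidene carbon (future A4) is removed by a Horner–Wadsworth–Emmons disconnection with formaldehyde, giving β-ketophosphonate 15. The C12–A5 bond is then cut as an enolate alkylation of diethyl (2-oxopropyl)phosphonate 13 by chloride 12. The classical acetoacetate alkylation followed by decarboxylative Mannich methylenation was set aside as the main line because it passes through a free β-keto acid, and the ynol ether is better kept under basic conditions throughout.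

**Ynol ether (12 from 10 from 9 from 7 and 8).** The silylated alkyne is traced to the 1,2-dichlorovinyl ether 10 (elimination, chlorine–lithium exchange, silylation), and the O–C bond to addition of the phenol 7 to trichloroethylene 8. The attack is on a linear sp carbon of dichloroacetylene, which is why the two ortho methoxyls do not stand in the way. The chain end is carried as a primary chloride (10 from 9) because chloride, unlike bromide, iodide or a sulfonate, tolerates n-BuLi at low temperature and can still be activated by iodide afterwards.

**Chain and ring B (7 from 6 from 2 and 4; 2 from 1; 4 from 3).** The C1–C2 bond is cut by a Wittig disconnection to benzyl-protected syringaldehyde 2 and the phosphonium salt 4 of 11-bromoundecan-1-ol 3, via ylide 5. The benzyl group is chosen because the hydrogenation that saturates alkene 6 also removes it, so protection costs one step and no deprotection step. All carbons of the target then come from syringaldehyde 1, the bromo alcohol 3, trichloroethylene 8, phosphonate 13 and formaldehyde.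

## Roads not taken

**Alternative 1: ring contraction of a thiacyclophane sulfone.** The cut is at C1–C2, reached through the 21-membered benzyl alkyl sulfone A2. In the forward direction A2 is halogenated in situ at the benzylic C1, closed by hydroxide to an episulfone and loses SO2 (Ramberg–Bäcklund reaction) to give the macrocyclic (E)-alkene A1. Hydrogenation and cleavage of three methyl ethers follow.
- Merits: A2 would be reached by closing the ring through sulfur, one of the most dependable macrocyclisations, and the extrusion is proven for cyclophanes. Every step is known chemistry, which the chosen plan cannot claim.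
- Weak points: the diaryl ether must be made first by arylating the phenol flanked by two methoxyls. Both arenes must carry differentiated side chains. Sulfur is introduced, oxidised and expelled, and the alkene is then reduced, so several steps after ring closure only remove auxiliary atoms. The route would be clearly longer than thirteen steps.
- Comparison: this road is safer step by step. Against that, the chosen plan builds ring A, the ether-bearing carbon and the macrocycle from one linear precursor and never has to arylate the hindered oxygen.

**Alternative 2: vinylogous macroetherification of a chloroenone, then aromatisation.** The cut is the O–A1 bond, with ring A held as a cyclohexenone. The phenoxide of the seco compound A4 adds to the chlorine-bearing carbon of its 3-chlorocyclohex-2-enone and chloride leaves, giving the racemic macrocyclic 3-aryloxycyclohexenone A3. A3 is dehydrogenated to the phenol and demethylated.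
- Merits: addition–elimination at a vinylogous acid chloride is easy even for a hindered phenoxide and needs no metal, and only known reaction types are involved.
- Weak points: building the six-membered ring of A4 with the long chain at A5 and chlorinating it while the ring B phenol is masked costs about as many steps as the present route spends before its key step. The ring closure is an ordinary substitution at high dilution. Ring A arrives one oxidation level too low, so a dehydrogenation must be done on a substrate with an electron-rich ring B and two benzylic positions. The stereocentre at A5 is made only to be destroyed.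
- Comparison: overall length is similar and the risk is lower. The chosen plan offers ring A directly at the aromatic level and four carbon–carbon bonds in the closing step.

**Alternative 3: SNAr macroetherification with latent hydroxyls, then double Dakin oxidation.** The cut is the O–B1 bond with reversed polarity. The unhindered ring A phenoxide of the seco compound A6 displaces fluoride at B1, activated by two ortho formyl groups, to give the macrocyclic dialdehyde A5. Both formyl groups are then converted into hydroxyls by Dakin (Baeyer–Villiger type) oxidation, and the A3 methyl ether is cleaved.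
- Merits: the ring closure uses an unhindered nucleophile and a doubly activated fluoride, a proven way to close diaryl ether macrocycles. This is more certain than the cycloaddition proposed here. The aldehydes serve twice, as activators and as hydroxyl precursors.
- Weak points: A6 needs a 2-fluoroisophthalaldehyde with the chain at its 5-position, and two aldehydes must be protected through the chain assembly. The first of the two oxidations takes place on a ring whose migrating ability rests only on an ortho aryloxy and a para alkyl group, so over-oxidation to the acid is a real danger.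
- Comparison: the ring closure is better, but two oxidation-state changes follow it. The chosen plan has all oxygen atoms in place from the start and ends with two simple acid-mediated unmaskings.

Key step: step 11

Assumption: alkene 6 is written as the Z isomer expected from a non-stabilised ylide, and the vinyl ethers 9 and 10 as the E isomers expected from anti addition to dichloroacetylene; neither geometry matters, since step 4 saturates the alkene and step 7 turns the vinyl ether into an alkyne.

Assumption: 15 and the transient 21 each have one stereocentre, formed racemic and removed again within the route.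

## Route

Step 1
Reactants: 1 syringaldehyde (4-hydroxy-3,5-dimethoxybenzaldehyde)
Product: 2 4-(benzyloxy)-3,5-dimethoxybenzaldehyde
Conditions: BnBr, K2CO3, DMF, rt to 50 °C
Reagents that add atoms: benzyl bromide, BrCc1ccccc1
Why: Williamson etherification of an acidic phenol with a benzylic bromide; the benzyl group keeps the phenoxide from deactivating the aldehyde in step 3 and is removed in step 4 without a step of its own.

Step 2
Reactants: 3 11-bromoundecan-1-ol
Product: 4 (11-hydroxyundecyl)triphenylphosphonium bromide
Conditions: PPh3, MeCN, reflux
Reagents that add atoms: triphenylphosphine, c1ccc(cc1)P(c1ccccc1)c1ccccc1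
Why: SN2 quaternisation of the phosphine by a primary bromide; the free hydroxyl does not interfere.

Step 3
Reactants: 4 (11-hydroxyundecyl)triphenylphosphonium bromide; 2 4-(benzyloxy)-3,5-dimethoxybenzaldehyde
Product: 6 (Z)-12-[4-(benzyloxy)-3,5-dimethoxyphenyl]dodec-11-en-1-ol, via alkoxide ylide 5 (not isolated)
Conditions: NaHMDS (2.1 equiv), THF, −78 to 0 °C; then 2, −78 °C to rt
Reagents that add atoms: none
Why: Wittig olefination with a non-stabilised ylide; two equivalents of base give the alkoxide ylide 5, which adds to the aldehyde and collapses through the oxaphosphetane to form the C1–C2 bond. The alkene geometry is of no consequence.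

Step 4
Reactants: 6 (Z)-12-[4-(benzyloxy)-3,5-dimethoxyphenyl]dodec-11-en-1-ol
Product: 7 4-(12-hydroxydodecyl)-2,6-dimethoxyphenol
Conditions: H2 (1 atm), Pd/C, EtOAc/EtOH, rt
Reagents that add atoms: none
Why: Heterogeneous hydrogenation saturates the styrene-type double bond and hydrogenolyses the benzyl ether in one operation, leaving a phenol and a primary alcohol that differ widely in acidity.

Step 5
Reactants: 7 4-(12-hydroxydodecyl)-2,6-dimethoxyphenol; 8 trichloroethylene
Product: 9 12-(4-{[(E)-1,2-dichloroethenyl]oxy}-3,5-dimethoxyphenyl)dodecan-1-ol
Conditions: K2CO3, DMF, 70 °C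
Reagents that add atoms: none
Why: Known O-dichlorovinylation of phenols: carbonate forms only the phenoxide and turns 8 into dichloroacetylene, to which the phenoxide adds anti. The attack is on a linear sp carbon, so the two ortho methoxyls are tolerated, and the alcohol stays protonated.

Step 6
Reactants: 9 12-(4-{[(E)-1,2-dichloroethenyl]oxy}-3,5-dimethoxyphenyl)dodecan-1-ol
Product: 10 5-(12-chlorododecyl)-2-{[(E)-1,2-dichloroethenyl]oxy}-1,3-dimethoxybenzene
Conditions: PPh3, CCl4, CH2Cl2, 40 °C
Reagents that add atoms: carbon tetrachloride, ClC(Cl)(Cl)Cl
Why: Appel reaction under neutral conditions; a primary chloride is chosen because it is inert to n-BuLi at low temperature in step 7 and can be activated by iodide in step 8.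

Step 7
Reactants: 10 5-(12-chlorododecyl)-2-{[(E)-1,2-dichloroethenyl]oxy}-1,3-dimethoxybenzene
Product: 12 {[4-(12-chlorododecyl)-2,6-dimethoxyphenoxy]ethynyl}tri(propan-2-yl)silane, via lithium aryloxyacetylide 11 (not isolated)
Conditions: n-BuLi (2.3 equiv), THF, −78 to −40 °C; then TIPSOTf, −78 °C to rt
Reagents that add atoms: triisopropylsilyl trifluoromethanesulfonate, CC(C)[Si](OS(=O)(=O)C(F)(F)F)(C(C)C)C(C)C
Why: Known route to aryl alkynyl ethers: the first equivalent of n-BuLi eliminates HCl to the chloroalkynyl ether, the second exchanges chlorine for lithium to give 11, and the silyl triflate caps the acetylide carbon. The bulky silyl group shields the ynol ether from base, nucleophiles and traces of acid in steps 8 to 10.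

Step 8
Reactants: 12 {[4-(12-chlorododecyl)-2,6-dimethoxyphenoxy]ethynyl}tri(propan-2-yl)silane; 13 diethyl (2-oxopropyl)phosphonate
Product: 15 diethyl {15-[3,5-dimethoxy-4-({[tri(propan-2-yl)silyl]ethynyl}oxy)phenyl]-2-oxopentadecan-3-yl}phosphonate (racemic), via alkyl iodide 14 (not isolated)
Conditions: 13 (2 equiv), NaH, THF, 0 °C to rt; then 12, NaI, THF/DMF, 60 °C
Reagents that add atoms: none
Why: C-alkylation of the stabilised sodium enolate of a β-ketophosphonate by the primary iodide 14, formed in the flask by Finkelstein exchange; excess 13 suppresses dialkylation. The new stereocentre is formed racemic and disappears in step 9.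

Step 9
Reactants: 15 diethyl {15-[3,5-dimethoxy-4-({[tri(propan-2-yl)silyl]ethynyl}oxy)phenyl]-2-oxopentadecan-3-yl}phosphonate
Product: 16 15-[3,5-dimethoxy-4-({[tri(propan-2-yl)silyl]ethynyl}oxy)phenyl]-3-methylidenepentadecan-2-one
Conditions: 37% aq CH2O, K2CO3, THF/H2O, rt to 40 °C
Reagents that add atoms: formaldehyde, C=O
Why: Horner–Wadsworth–Emmons olefination with formaldehyde places the methylidene exactly on the phosphonate-bearing carbon; the medium is basic throughout, so the ynol ether is not exposed to acid.

Step 10
Reactants: 16 15-[3,5-dimethoxy-4-({[tri(propan-2-yl)silyl]ethynyl}oxy)phenyl]-3-methylidenepentadecan-2-one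
Product: 18 1-diazo-15-[3,5-dimethoxy-4-({[tri(propan-2-yl)silyl]ethynyl}oxy)phenyl]-3-methylidenepentadecan-2-one, via trifluoroacetyl diketone 17 (not isolated)
Conditions: LiHMDS, THF, −78 °C; CF3CO2CH2CF3, −78 °C; then MsN3, Et3N, H2O (1 equiv), MeCN, rt, in the dark
Reagents that add atoms: methanesulfonyl azide, CS(=O)(=O)N=[N+]=[N-]; 2,2,2-trifluoroethyl trifluoroacetate, FC(F)(F)COC(=O)C(F)(F)F (its atoms are kept only in 17)
Why: Detrifluoroacetylative diazo transfer, the standard access to diazo ketones of enones: the kinetic enolate of the methyl group is trifluoroacetylated to 17, whose activated methylene takes the diazo group from mesyl azide while the trifluoroacetyl group leaves on the sulfonamide. The hindered, silyl-capped aryloxyalkyne should react with the azide far more slowly than the diketone enolate does.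

Step 11
Reactants: 18 1-diazo-15-[3,5-dimethoxy-4-({[tri(propan-2-yl)silyl]ethynyl}oxy)phenyl]-3-methylidenepentadecan-2-one
Product: 24 macrocyclic silylphenol (20-membered diaryl ether; OH at A3, tri(propan-2-yl)silyl at A2, OMe at B2 and B6), via vinylketene 19 (not isolated), via cyclobutenone reservoir 20 (not isolated), via macrocyclic vinylcyclobutenone 21 (not isolated), via dienylketene 22 (not isolated), via cyclohexadienone 23 (not isolated)
Conditions: hν (medium-pressure Hg lamp, Pyrex filter), degassed toluene (0.001 M, 18 added slowly), rt; then 110 °C
Reagents that add atoms: none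
Why: Proposed new method: excitation of the diazo enone expels N2 and the alkenyl group shifts to the carbene carbon (Wolff rearrangement, forming A5–A6) to give vinylketene 19, which is either caught by the tethered ynol ether or closes to cyclobutenone 20, a store that reopens to 19 at 110 °C. The [2+2] cycloaddition joins the nucleophilic silyl-bearing alkyne carbon to the ketene carbonyl carbon (A2–A3) and the aryloxy carbon to the ketene α-carbon (A1–A6); this closes the four-membered ring of 21 and with it the 20-membered ring, as a cycloaddition across the ends of a strain-free sixteen-atom tether. Thermal 4π conrotatory opening of 21 gives dienylketene 22, whose 6π disrotatory electrocyclisation (A3–A4) closes ring A as dienone 23, and tautomerisation gives phenol 24. The closest known reaction type is the photochemical Wolff variant of the Danheiser benzannulation of diazo enones with alkoxy and siloxy alkynes, known only between two separate molecules; the thermal cyclobutenone variant of the same benzannulation supports the heated stage. No stereocentre remains: the single stereocentre of 21 is formed without control and is destroyed in the ring opening. The step needs regioselectivity in the [2+2] event, secured by the polarisation of the ynol ether, by the β-silyl effect and by the two flanking methoxyls, which twist the aryloxy oxygen out of conjugation with ring B so that it donates into the alkyne. It also needs ring closure to win over ketene dimerisation and intermolecular cycloaddition, which the high dilution and the reversible storage of 19 as 20 should secure; the aryl ynol ether has no β-hydrogen for retro-ene loss of ketene and should last through the heating.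

Step 12
Reactants: 24 macrocyclic silylphenol
Product: 25 macrocyclic phenol dimethyl ether (20-membered diaryl ether; OH at A3, H at A2, OMe at B2 and B6)
Conditions: TFA, CH2Cl2, 0 °C to rt
Reagents that add atoms: none
Why: Electrophilic ipso-protodesilylation of an arylsilane: A2 is ortho to the hydroxyl and the aryloxy group and para to the chain, the most electron-rich and most congested position, so protonation there and loss of silicon are favoured. Methyl ethers and the diaryl ether are inert to TFA.

Step 13
Reactants: 25 macrocyclic phenol dimethyl ether
Product: 26 target triphenol (20-membered diaryl ether; OH at A3, B2 and B6)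
Conditions: BBr3, CH2Cl2, −78 °C to rt; then MeOH, H2O
Reagents that add atoms: none
Why: Lewis-acid cleavage of the two aryl methyl ethers by bromide attack on the boron-activated methyl groups; diaryl ether bonds are not cleaved, and the acidic, non-oxidising conditions suit the air-sensitive triphenol.

## Compound list

1 | syringaldehyde (4-hydroxy-3,5-dimethoxybenzaldehyde) | COc1cc(C=O)cc(OC)c1O | starting material
2 | 4-(benzyloxy)-3,5-dimethoxybenzaldehyde | COc1cc(C=O)cc(OC)c1OCc1ccccc1 | intermediate
3 | 11-bromoundecan-1-ol | OCCCCCCCCCCCBr | starting material
4 | (11-hydroxyundecyl)triphenylphosphonium bromide | OCCCCCCCCCCC[P+](c1ccccc1)(c1ccccc1)c1ccccc1.[Br-] | intermediate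
5 | sodium 11-(triphenylphosphoranylidene)undecan-1-olate | [Na+].[O-]CCCCCCCCCCC=P(c1ccccc1)(c1ccccc1)c1ccccc1 | intermediate (not isolated)
6 | (Z)-12-[4-(benzyloxy)-3,5-dimethoxyphenyl]dodec-11-en-1-ol | COc1cc(/C=C\CCCCCCCCCCO)cc(OC)c1OCc1ccccc1 | intermediate
7 | 4-(12-hydroxydodecyl)-2,6-dimethoxyphenol | COc1cc(CCCCCCCCCCCCO)cc(OC)c1O | intermediate
8 | trichloroethylene | ClC=C(Cl)Cl | starting material
9 | 12-(4-{[(E)-1,2-dichloroethenyl]oxy}-3,5-dimethoxyphenyl)dodecan-1-ol | COc1cc(CCCCCCCCCCCCO)cc(OC)c1O/C(Cl)=C\Cl | intermediate
10 | 5-(12-chlorododecyl)-2-{[(E)-1,2-dichloroethenyl]oxy}-1,3-dimethoxybenzene | COc1cc(CCCCCCCCCCCCCl)cc(OC)c1O/C(Cl)=C\Cl | intermediate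
11 | lithium [4-(12-chlorododecyl)-2,6-dimethoxyphenoxy]ethynide | [Li]C#COc1c(OC)cc(CCCCCCCCCCCCCl)cc1OC | intermediate (not isolated)
12 | {[4-(12-chlorododecyl)-2,6-dimethoxyphenoxy]ethynyl}tri(propan-2-yl)silane | COc1cc(CCCCCCCCCCCCCl)cc(OC)c1OC#C[Si](C(C)C)(C(C)C)C(C)C | intermediate
13 | diethyl (2-oxopropyl)phosphonate | CCOP(=O)(CC(C)=O)OCC | starting material
14 | {[4-(12-iodododecyl)-2,6-dimethoxyphenoxy]ethynyl}tri(propan-2-yl)silane | COc1cc(CCCCCCCCCCCCI)cc(OC)c1OC#C[Si](C(C)C)(C(C)C)C(C)C | intermediate (not isolated)
15 | diethyl {15-[3,5-dimethoxy-4-({[tri(propan-2-yl)silyl]ethynyl}oxy)phenyl]-2-oxopentadecan-3-yl}phosphonate, racemic | CCOP(=O)(OCC)C(C(C)=O)CCCCCCCCCCCCc1cc(OC)c(OC#C[Si](C(C)C)(C(C)C)C(C)C)c(OC)c1 | intermediate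
16 | 15-[3,5-dimethoxy-4-({[tri(propan-2-yl)silyl]ethynyl}oxy)phenyl]-3-methylidenepentadecan-2-one | CC(=O)C(=C)CCCCCCCCCCCCc1cc(OC)c(OC#C[Si](C(C)C)(C(C)C)C(C)C)c(OC)c1 | intermediate
17 | 17-[3,5-dimethoxy-4-({[tri(propan-2-yl)silyl]ethynyl}oxy)phenyl]-1,1,1-trifluoro-5-methylideneheptadecane-2,4-dione | FC(F)(F)C(=O)CC(=O)C(=C)CCCCCCCCCCCCc1cc(OC)c(OC#C[Si](C(C)C)(C(C)C)C(C)C)c(OC)c1 | intermediate (not isolated)
18 | 1-diazo-15-[3,5-dimethoxy-4-({[tri(propan-2-yl)silyl]ethynyl}oxy)phenyl]-3-methylidenepentadecan-2-one | [N-]=[N+]=CC(=O)C(=C)CCCCCCCCCCCCc1cc(OC)c(OC#C[Si](C(C)C)(C(C)C)C(C)C)c(OC)c1 | intermediate (precursor of the key step)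
19 | 15-[3,5-dimethoxy-4-({[tri(propan-2-yl)silyl]ethynyl}oxy)phenyl]-3-methylidenepentadec-1-en-1-one (vinylketene) | O=C=CC(=C)CCCCCCCCCCCCc1cc(OC)c(OC#C[Si](C(C)C)(C(C)C)C(C)C)c(OC)c1 | intermediate (not isolated)
20 | 3-{12-[3,5-dimethoxy-4-({[tri(propan-2-yl)silyl]ethynyl}oxy)phenyl]dodecyl}cyclobut-2-en-1-one | O=C1C=C(CCCCCCCCCCCCc2cc(OC)c(OC#C[Si](C(C)C)(C(C)C)C(C)C)c(OC)c2)C1 | intermediate (not isolated)
21 | macrocyclic vinylcyclobutenone: cyclobut-2-enone with C=O as future A3, silyl on the α-carbon (A2), aryloxy on the β-carbon (A1), and the sp3 carbon (A6) bonded to the methylidene-bearing carbon A5; racemic | O=C1C([Si](C(C)C)(C(C)C)C(C)C)=C2Oc3c(OC)cc(CCCCCCCCCCCCC(=C)C12)cc3OC | intermediate (not isolated)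
22 | macrocyclic dienylketene O=C=C(Si)–C(OAr)=CH–C(=CH2)–chain, ketenyl and alkenyl groups cis on the central double bond | O=C=C([Si](C(C)C)(C(C)C)C(C)C)/C1=C\C(=C)CCCCCCCCCCCCc2cc(OC)c(O1)c(OC)c2 | intermediate (not isolated)
23 | macrocyclic cyclohexa-2,4-dienone, keto tautomer of 24 with CH2 at A4 | O=C1CC2=CC(=C1[Si](C(C)C)(C(C)C)C(C)C)Oc3c(OC)cc(cc3OC)CCCCCCCCCCCC2 | intermediate (not isolated)
24 | macrocyclic silylphenol: 20-membered diaryl ether, OH at A3, tri(propan-2-yl)silyl at A2, OMe at B2 and B6 | COc1cc2CCCCCCCCCCCCc3cc(O)c([Si](C(C)C)(C(C)C)C(C)C)c(c3)Oc1c(OC)c2 | intermediate (product of the key step)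
25 | macrocyclic phenol dimethyl ether: OH at A3, H at A2, OMe at B2 and B6 | COc1cc2CCCCCCCCCCCCc3cc(O)cc(c3)Oc1c(OC)c2 | intermediate
26 | target triphenol: OH at A3, B2 and B6 | Oc1cc2cc(c1)Oc1c(O)cc(cc1O)CCCCCCCCCCCC2 | target

## Step count and risks

Total: 13 steps. Longest linear sequence: 12 steps (1 to 2, then steps 3 to 13); step 2 is the only side branch.

**Step 11 (key step).** The most likely failure is that ring closure loses to intermolecular cycloaddition, ketene dimerisation or slow decay of the vinylketene. The reason is that the nucleophilic alkyne carbon carries a bulky silyl group and the effective molarity of a 20-membered closure is low. Photodegradation of the aryloxyalkyne during a long irradiation is a second possibility.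

The fallback gives up building ring A and uses known chemistry; it sets out from 6 and rejoins the route at 26.
- The alcohol of 6 would be converted (I2, PPh3, imidazole) into 2-(benzyloxy)-5-[(Z)-12-iodododec-1-en-1-yl]-1,3-dimethoxybenzene F1.
- Zinc insertion would give the alkylzinc iodide F2.
- Negishi coupling (Pd(OAc)2, SPhos) with 2-(3-bromo-5-methoxyphenyl)-4,4,5,5-tetramethyl-1,3,2-dioxaborolane would attach ring A as the pinacol boronate F3.
- Periodate cleavage of the pinacol ester would give the boronic acid F4.
- Hydrogenation of alkene and benzyl ether would give the phenol boronic acid F5.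
- Chan–Lam macroetherification (Cu(OAc)2, pyridine, air, molecular sieves, high dilution) would close the ring to the macrocyclic trimethyl ether F6.
- BBr3 as in step 13 would then give 26.

This fallback arylates the hindered phenol, which the main plan avoids.

**Step 10.** The most likely failure is cycloaddition of the sulfonyl azide to the electron-rich alkyne, or deprotonation at the allylic γ-position instead of the methyl group.

The fallback reaches the vinylketene without a diazo compound; it sets out from 12 and rejoins at 20.
- Magnesium insertion into 12 would give the Grignard reagent F7.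
- 1,2-Addition to 3-ethoxycyclobut-2-en-1-one would give the carbinol F8.
- Brief treatment with dilute aqueous acid would hydrolyse and transpose F8 to cyclobutenone 20.
- 20 would then be heated at high dilution as in the second stage of step 11 to give 24.

The short acid contact is the point to watch for the ynol ether.

**Step 7.** The most likely failure is loss of the primary chloride, by elimination, substitution or acetylide alkylation, if the hindered dichlorovinyl ether needs warming to complete the elimination and exchange.

The fallback removes the halide from the organolithium step; it sets out from 9 and rejoins at 15.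
- 9 would be protected as 2-{[12-(4-{[(E)-1,2-dichloroethenyl]oxy}-3,5-dimethoxyphenyl)dodecyl]oxy}oxane F9.
- Treatment with n-BuLi and then TIPSOTf as in step 7 would give the silylated ynol ether tetrahydropyranyl ether F10.
- Direct conversion with PPh3 and CBr4 would give {[4-(12-bromododecyl)-2,6-dimethoxyphenoxy]ethynyl}tri(propan-2-yl)silane F11.
- F11 would alkylate the sodium enolate of 13 to give 15.

**Step 8.** The most likely failure is sluggish alkylation by the weakly nucleophilic phosphonate enolate, with elimination of the iodide or O-alkylation taking over.

The fallback uses a more nucleophilic enolate and introduces the methylidene differently; it sets out from 12 and rejoins at 16.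
- Alkylation of methyl acetoacetate (K2CO3, NaI) would give methyl 2-acetyl-14-[3,5-dimethoxy-4-({[tri(propan-2-yl)silyl]ethynyl}oxy)phenyl]tetradecanoate F12.
- Saponification with LiOH would give the β-keto acid F13.
- Decarboxylative Mannich methylenation (aqueous CH2O, Et2NH, buffered near neutral) would give 16.

The price is the brief handling of a free β-keto acid beside the acid-labile ynol ether.

## Further compounds

F1 | step 11 | 2-(benzyloxy)-5-[(Z)-12-iodododec-1-en-1-yl]-1,3-dimethoxybenzene | COc1cc(/C=C\CCCCCCCCCCI)cc(OC)c1OCc1ccccc1
F2 | step 11 | {(Z)-12-[4-(benzyloxy)-3,5-dimethoxyphenyl]dodec-11-en-1-yl}zinc iodide | COc1cc(/C=C\CCCCCCCCCC[Zn]I)cc(OC)c1OCc1ccccc1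
F3 | step 11 | 2-{3-[(Z)-12-(4-benzyloxy-3,5-dimethoxyphenyl)dodec-11-en-1-yl]-5-methoxyphenyl}-4,4,5,5-tetramethyl-1,3,2-dioxaborolane | COc1cc(CCCCCCCCCC/C=C\c2cc(OC)c(OCc3ccccc3)c(OC)c2)cc(c1)B1OC(C)(C)C(C)(C)O1
F4 | step 11 | {3-[(Z)-12-(4-benzyloxy-3,5-dimethoxyphenyl)dodec-11-en-1-yl]-5-methoxyphenyl}boronic acid | COc1cc(CCCCCCCCCC/C=C\c2cc(OC)c(OCc3ccccc3)c(OC)c2)cc(c1)B(O)O
F5 | step 11 | {3-[12-(4-hydroxy-3,5-dimethoxyphenyl)dodecyl]-5-methoxyphenyl}boronic acid | COc1cc(CCCCCCCCCCCCc2cc(OC)c(O)c(OC)c2)cc(c1)B(O)O
F6 | step 11 | macrocyclic trimethyl ether: 20-membered diaryl ether with OMe at A3, B2 and B6 | COc1cc2CCCCCCCCCCCCc3cc(OC)cc(c3)Oc1c(OC)c2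
F7 | step 10 | {12-[3,5-dimethoxy-4-({[tri(propan-2-yl)silyl]ethynyl}oxy)phenyl]dodecyl}magnesium chloride | Cl[Mg]CCCCCCCCCCCCc1cc(OC)c(OC#C[Si](C(C)C)(C(C)C)C(C)C)c(OC)c1
F8 | step 10 | 1-{12-[3,5-dimethoxy-4-({[tri(propan-2-yl)silyl]ethynyl}oxy)phenyl]dodecyl}-3-ethoxycyclobut-2-en-1-ol, racemic | CCOC1=CC(O)(CCCCCCCCCCCCc2cc(OC)c(OC#C[Si](C(C)C)(C(C)C)C(C)C)c(OC)c2)C1
F9 | step 7 | 2-{[12-(4-{[(E)-1,2-dichloroethenyl]oxy}-3,5-dimethoxyphenyl)dodecyl]oxy}oxane, racemic | COc1cc(CCCCCCCCCCCCOC2CCCCO2)cc(OC)c1O/C(Cl)=C\Cl
F10 | step 7 | ({2,6-dimethoxy-4-[12-(oxan-2-yloxy)dodecyl]phenoxy}ethynyl)tri(propan-2-yl)silane, racemic | COc1cc(CCCCCCCCCCCCOC2CCCCO2)cc(OC)c1OC#C[Si](C(C)C)(C(C)C)C(C)C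
F11 | step 7 | {[4-(12-bromododecyl)-2,6-dimethoxyphenoxy]ethynyl}tri(propan-2-yl)silane | COc1cc(CCCCCCCCCCCCBr)cc(OC)c1OC#C[Si](C(C)C)(C(C)C)C(C)C
F12 | step 8 | methyl 2-acetyl-14-[3,5-dimethoxy-4-({[tri(propan-2-yl)silyl]ethynyl}oxy)phenyl]tetradecanoate, racemic | COC(=O)C(C(C)=O)CCCCCCCCCCCCc1cc(OC)c(OC#C[Si](C(C)C)(C(C)C)C(C)C)c(OC)c1
F13 | step 8 | 2-acetyl-14-[3,5-dimethoxy-4-({[tri(propan-2-yl)silyl]ethynyl}oxy)phenyl]tetradecanoic acid, racemic | OC(=O)C(C(C)=O)CCCCCCCCCCCCc1cc(OC)c(OC#C[Si](C(C)C)(C(C)C)C(C)C)c(OC)c1
A1 | alternative 1 | macrocyclic (E)-C1–C2 alkene, trimethyl ether | COc1cc2/C=C/CCCCCCCCCCc3cc(OC)cc(c3)Oc1c(OC)c2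
A2 | alternative 1 | 21-membered benzyl alkyl sulfone (SO2 between C1 and C2), trimethyl ether | COc1cc2CS(=O)(=O)CCCCCCCCCCCc3cc(OC)cc(c3)Oc1c(OC)c2
A3 | alternative 2 | racemic macrocyclic 3-aryloxycyclohex-2-enone (ring A as its dihydro keto form), OMe at B2 and B6 | COc1cc2CCCCCCCCCCCCC3CC(=O)C=C(C3)Oc1c(OC)c2
A4 | alternative 2 | 3-chloro-5-[12-(4-hydroxy-3,5-dimethoxyphenyl)dodecyl]cyclohex-2-en-1-one, racemic | COc1cc(CCCCCCCCCCCCC2CC(=O)C=C(Cl)C2)cc(OC)c1O
A5 | alternative 3 | macrocyclic diaryl ether with formyl groups at B2 and B6 and OMe at A3 | O=Cc1cc2CCCCCCCCCCCCc3cc(OC)cc(c3)Oc1c(C=O)c2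
A6 | alternative 3 | 2-fluoro-5-[12-(3-hydroxy-5-methoxyphenyl)dodecyl]benzene-1,3-dicarbaldehyde | O=Cc1cc(CCCCCCCCCCCCc2cc(O)cc(OC)c2)cc(C=O)c1F
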